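**Plan**

1. Numbering (longipinane): C1 ketone, C2=C3(Me), bridgeheads C4 and C11, one-carbon bridges C5 (H, C6) and C10 (Me, C9), C6 = CMe2, C7–C9 carbinols. Cuts, in order: both esters; C9–C10 (seven-membered ring) together with C10–CH3 (from C10=CH2); the methylidene back to a cyclobutanone; C10–C11 and C4–C5 (ketene–alkene [2+2]); C5=C11 (cross-metathesis); C7–C8 (glycolate aldol).
2. Feature used: C10 is the methyl-bearing one-carbon bridge of the cyclobutane C4–C5–C11–C10 inside the bicyclo[3.1.1]heptene, and the C6–C9 chain on C5 points to the same cyclobutane face. As an exocyclic methylidene, C10 is a latent tertiary radical, so one hydrogen-atom transfer makes the methyl, the quaternary centre, the C9 carbinol and the ring C5–C6–C7–C8–C9–C10 across the cyclobutane diagonal.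
3. Forward: open-chain dienoic acid → cyclobutanone plus six-membered ring in one operation → C10=CH2 → seven-membered ring (key step) → O8 isovalerate, C1 ketone, O7 angelate.
4. Stereochemistry: C7 and C8 from the (R)-benzyloxazolidinone aldol; C4, C5, C11 relative from suprafacial addition to the E-alkene, absolute by separating the two diastereomers that carry the enantiopure C7/C8 unit; C10 by ring constraint; C9 by Felkin–Anh control from C8.

Key step: step 11

Remark: 2,2-dimethylbut-3-enal is taken as a purchasable building block; if it has to be made, one oxidation of 2,2-dimethylbut-3-en-1-ol supplies it.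

**Step 1**
Reactants: 1 (R)-4-benzyloxazolidin-2-one; 2 (benzyloxy)acetyl chloride
Product: 3 (R)-4-benzyl-3-[2-(benzyloxy)acetyl]oxazolidin-2-one
Conditions: n-BuLi, THF, −78 °C; then 2, −78 → 0 °C
Reagents that add atoms: none
Why: N-acylation of the lithiated oxazolidinone by the acid chloride is the standard imide formation and puts the glycolate unit (C8, C9) on the chiral auxiliary.

**Step 2**
Reactants: 3 (R)-4-benzyl-3-[2-(benzyloxy)acetyl]oxazolidin-2-one; 4 2,2-dimethylbut-3-enal
Product: 6 (R)-4-benzyl-3-[(2R,3S)-2-(benzyloxy)-3-hydroxy-4,4-dimethylhex-5-enoyl]oxazolidin-2-one, via Z-boron enolate 5 (not isolated)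
Conditions: Bu2BOTf, Et3N, CH2Cl2, −78 → 0 °C; 4, −78 → 0 °C; pH 7 buffer, MeOH, H2O2
Reagents that add atoms: none
Why: Evans syn-glycolate aldol through a Zimmerman–Traxler chair, in which the (R)-auxiliary sets C8 (2R) and C7 (3S) syn, i.e. 7,8-threo as in the target, and the non-enolisable aldehyde cannot self-condense.

**Step 3**
Reactants: 6 (R)-4-benzyl-3-[(2R,3S)-2-(benzyloxy)-3-hydroxy-4,4-dimethylhex-5-enoyl]oxazolidin-2-one
Product: 7 (2R,3S)-2-(benzyloxy)-3-hydroxy-N-methoxy-N,4,4-trimethylhex-5-enamide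
Conditions: MeNH(OMe)·HCl, AlMe3, CH2Cl2, −10 → 0 °C; aq. Rochelle salt
Reagents that add atoms: N,O-dimethylhydroxylamine hydrochloride (CNOC.Cl)
Why: Aluminium-amide transamidation of a β-hydroxy N-acyloxazolidinone (Weinreb amide formation) removes the auxiliary without epimerisation and keeps C9 at the acyl oxidation level needed later.

**Step 4**
Reactants: 7 (2R,3S)-2-(benzyloxy)-3-hydroxy-N-methoxy-N,4,4-trimethylhex-5-enamide
Product: 8 (2R,3S)-2-(benzyloxy)-3-[(tert-butyldimethylsilyl)oxy]-N-methoxy-N,4,4-trimethylhex-5-enamide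
Conditions: TBSOTf, 2,6-lutidine, CH2Cl2, 0 °C → rt
Reagents that add atoms: tert-butyldimethylsilyl trifluoromethanesulfonate (CC(C)(C)[Si](C)(C)OS(=O)(=O)C(F)(F)F)
Why: Silylation of the hindered neopentyl carbinol with the silyl triflate is standard and leaves O7 (silyl) and O8 (benzyl) differently protected for the later site-selective acylations.

**Step 5**
Reactants: 9 hex-5-en-2-one; 10 diethylphosphonoacetic acid
Product: 11 (2E)-3-methylhepta-2,6-dienoic acid
Conditions: NaH (2.2 equiv), THF, 0 °C; 9, 0 °C → reflux; aq. HCl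
Reagents that add atoms: none
Why: Horner–Wadsworth–Emmons olefination of the methyl ketone with the phosphonate dianion gives the trisubstituted enoic acid directly with the E isomer favoured, and a minor 2Z isomer need not be removed because both converge on 16 after steps 7 and 8.

**Step 6**
Reactants: 8 (2R,3S)-2-(benzyloxy)-3-[(tert-butyldimethylsilyl)oxy]-N-methoxy-N,4,4-trimethylhex-5-enamide; 11 (2E)-3-methylhepta-2,6-dienoic acid
Product: 12 (2E,6E,9S,10R)-10-(benzyloxy)-9-[(tert-butyldimethylsilyl)oxy]-11-[methoxy(methyl)amino]-3,8,8-trimethyl-11-oxoundeca-2,6-dienoic acid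
Conditions: second-generation Hoveyda–Grubbs catalyst (10 mol %), 11 (3 equiv), CH2Cl2, 40 °C
Reagents that add atoms: none
Why: Olefin cross-metathesis pairs a readily homodimerising terminal alkene (in excess) with the neopentylic vinyl group, which does not homodimerise, and should give the E-alkene C5=C11, while the conjugated trisubstituted alkene and the free acid are inert to the ruthenium carbene.

**Step 7**
Reactants: 12 (2E,6E,9S,10R)-10-(benzyloxy)-9-[(tert-butyldimethylsilyl)oxy]-11-[methoxy(methyl)amino]-3,8,8-trimethyl-11-oxoundeca-2,6-dienoic acid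
Product: 15 (2R,3S)-2-(benzyloxy)-3-[(tert-butyldimethylsilyl)oxy]-N-methoxy-N,4-dimethyl-4-[(1R,5R,7R)-2-methylidene-6-oxobicyclo[3.1.1]heptan-7-yl]pentanamide, via acid chloride 13 (not isolated), via vinylketene 14 (not isolated)
Conditions: (COCl)2, DMF (cat.), CH2Cl2, 0 °C → rt; concentrate; slow addition to Et3N, toluene, 110 °C (0.01 M); chromatography
Reagents that add atoms: none
Why: γ-Dehydrochlorination of 13 gives the vinylketene, whose intramolecular thermal ketene–alkene [2+2] should close in the bridged sense because the electrophilic ketene carbon C10 bonds to the unhindered C11 rather than to C5 (flanked by quaternary C6) before C4 closes onto C5; suprafacial addition to the E-alkene fixes C4, C11 and C5 relative to each other with the chain on C5 anti to the three-carbon bridge, whereas the C7/C8 centres are too remote to bias the absolute sense reliably, so the diastereomer with the mirror-image bicyclic core is expected alongside 15 and is removed by chromatography at this stage.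

**Step 8**
Reactants: 15 (2R,3S)-2-(benzyloxy)-3-[(tert-butyldimethylsilyl)oxy]-N-methoxy-N,4-dimethyl-4-[(1R,5R,7R)-2-methylidene-6-oxobicyclo[3.1.1]heptan-7-yl]pentanamide
Product: 16 (2R,3S)-2-(benzyloxy)-3-[(tert-butyldimethylsilyl)oxy]-N-methoxy-N,4-dimethyl-4-[(1R,5R,7R)-2-methyl-6-oxobicyclo[3.1.1]hept-2-en-7-yl]pentanamide
Conditions: RuHCl(CO)(PPh3)3 (5 mol %), toluene, 80 °C
Reagents that add atoms: none
Why: Ruthenium-hydride addition/β-hydride elimination moves the exocyclic methylidene into the ring to the more stable trisubstituted C2=C3 alkene (the β-pinene to α-pinene type isomerisation) by a non-radical path that does not open the cyclobutane, and it cannot go further because C4 is a bridgehead.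

**Step 9**
Reactants: 16 (2R,3S)-2-(benzyloxy)-3-[(tert-butyldimethylsilyl)oxy]-N-methoxy-N,4-dimethyl-4-[(1R,5R,7R)-2-methyl-6-oxobicyclo[3.1.1]hept-2-en-7-yl]pentanamide
Product: 17 (2R,3S)-2-(benzyloxy)-3-[(tert-butyldimethylsilyl)oxy]-N-methoxy-N,4-dimethyl-4-[(1R,5R,7R)-2-methyl-6-methylidenebicyclo[3.1.1]hept-2-en-7-yl]pentanamide
Conditions: Ph3PCH3Br, KN(SiMe3)2, THF, 0 °C; then 16, −78 → 0 °C
Reagents that add atoms: methyltriphenylphosphonium bromide (C[P+](c1ccccc1)(c1ccccc1)c1ccccc1.[Br-])
Why: Wittig methylenation of the strained, non-enolisable cyclobutanone (both α-carbons are bridgeheads) is fast at low temperature, where the ylide leaves the Weinreb amide alone, and brings in the C15 carbon as the methylidene on C10.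

**Step 10**
Reactants: 17 (2R,3S)-2-(benzyloxy)-3-[(tert-butyldimethylsilyl)oxy]-N-methoxy-N,4-dimethyl-4-[(1R,5R,7R)-2-methyl-6-methylidenebicyclo[3.1.1]hept-2-en-7-yl]pentanamide
Product: 18 (2R,3S)-2-(benzyloxy)-3-[(tert-butyldimethylsilyl)oxy]-4-methyl-4-[(1R,5R,7R)-2-methyl-6-methylidenebicyclo[3.1.1]hept-2-en-7-yl]pentanal
Conditions: i-Bu2AlH, THF, −78 °C; aq. Rochelle salt
Reagents that add atoms: none
Why: Hydride reduction of a Weinreb amide stops at the chelated tetrahedral intermediate and releases the α-benzyloxy aldehyde on work-up without epimerising C8, and the isolated alkenes are untouched.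

**Step 11**
Reactants: 18 (2R,3S)-2-(benzyloxy)-3-[(tert-butyldimethylsilyl)oxy]-4-methyl-4-[(1R,5R,7R)-2-methyl-6-methylidenebicyclo[3.1.1]hept-2-en-7-yl]pentanal
Product: 19 (4R,5R,7S,8S,9S,10S,11R)-8-(benzyloxy)-7-[(tert-butyldimethylsilyl)oxy]longipin-2-en-9-ol
Conditions: chloro[N,N′-bis(3,5-di-tert-butylsalicylidene)-1,2-cyclohexanediaminato]cobalt (10 mol %), CrCl3·3THF (30 mol %), PhSiH3, THF, rt, 0.005 M; then K2CO3, aq. MeOH
Reagents that add atoms: none
Why: Proposed new method: a trivalent cobalt hydride formed from the salen complex and the silane transfers a hydrogen atom to the exocyclic CH2 on C10 (Markovnikov), which makes the C15 methyl and the tertiary cyclobutyl radical at C10; divalent chromium intercepts this radical as an alkylchromium species (or reduces the alkoxy radical after direct addition), and the carbon–chromium bond adds to the C9 aldehyde. The closest known reaction types are the cobalt/chromium-catalysed branch-selective hydrogen-atom-transfer coupling of alkenes with aldehydes (intermolecular) and the iron-mediated hydrogen-atom-transfer cyclisation of alkene-tethered ketones through tertiary radicals; the intramolecular case through a tertiary cyclobutyl radical onto an aldehyde is the extension. The step closes the cycloheptane C5–C6–C7–C8–C9–C10–C4 (the four-carbon bridge across the cyclobutane diagonal) by 7-exo-trig attack on the carbonyl carbon. C10 is controlled by the ring, because the tether hangs from C5 on the cyclobutane face anti to the C1–C3 bridge, so C9 can bond only to that face of the planar radical and the methyl is forced syn to the three-carbon bridge. C9 is set by Felkin–Anh control from C8: in the ring transition state the C8–OBn bond lies anti to the incoming C10, which leads to the 8,9-cis (9S) alcohol. The step needs hydrogen-atom transfer at the exocyclic 1,1-disubstituted alkene rather than at the trisubstituted C2=C3 alkene, and radical capture faster than cyclobutane β-scission; these are secured by the faster transfer to unhindered terminal methylidenes, by the lack of any hydrogen that C10 could give back without forming a bridgehead alkene, and by high dilution with a chromium loading that keeps capture fast.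

**Step 12**
Reactants: 19 (4R,5R,7S,8S,9S,10S,11R)-8-(benzyloxy)-7-[(tert-butyldimethylsilyl)oxy]longipin-2-en-9-ol
Product: 20 (4R,5R,7S,8S,9S,10S,11R)-7-[(tert-butyldimethylsilyl)oxy]longipin-2-ene-8,9-diol
Conditions: lithium 4,4′-di-tert-butylbiphenylide, THF, −78 °C; NH4Cl at −78 °C
Reagents that add atoms: none
Why: Single-electron reductive cleavage of the benzyl ether by the arene radical anion spares the silyl ether and the isolated alkene (no carbonyl group is present at this stage), and the cold quench prevents silyl migration from O7 to O8.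

**Step 13**
Reactants: 20 (4R,5R,7S,8S,9S,10S,11R)-7-[(tert-butyldimethylsilyl)oxy]longipin-2-ene-8,9-diol
Product: 21 (4R,5R,7S,8S,9S,10S,11R)-7-[(tert-butyldimethylsilyl)oxy]-9-hydroxylongipin-2-en-8-yl 3-methylbutanoate
Conditions: (i-PrCH2CO)2O, DMAP (cat.), Et3N, CH2Cl2, −20 → 0 °C
Reagents that add atoms: 3-methylbutanoic anhydride (CC(C)CC(=O)OC(=O)CC(C)C)
Why: DMAP-catalysed acylation should select the C8 hydroxyl, which is flanked only by CH carbons, over the C9 hydroxyl, which is neopentylic to the quaternary cyclobutane carbon C10.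

**Step 14**
Reactants: 21 (4R,5R,7S,8S,9S,10S,11R)-7-[(tert-butyldimethylsilyl)oxy]-9-hydroxylongipin-2-en-8-yl 3-methylbutanoate
Product: 22 (4R,5S,7S,8S,9S,10R,11R)-7-[(tert-butyldimethylsilyl)oxy]-9-hydroxy-1-oxolongipin-2-en-8-yl 3-methylbutanoate
Conditions: Rh2(cap)4 (dirhodium tetrakis(caprolactamate), 1 mol %), t-BuOOH (70 % aq.), CH2Cl2, rt
Reagents that add atoms: tert-butyl hydroperoxide (CC(C)(C)OO)
Why: Peroxide-based allylic oxidation converts the ring CH2 (C1) next to the trisubstituted alkene into the enone, as α-pinene is oxidised to verbenone (the bridgehead C4–H cannot react and the methyl is less reactive), while the hindered, unactivated C9 carbinol should survive.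

**Step 15**
Reactants: 22 (4R,5S,7S,8S,9S,10R,11R)-7-[(tert-butyldimethylsilyl)oxy]-9-hydroxy-1-oxolongipin-2-en-8-yl 3-methylbutanoate
Product: 23 (4R,5S,7S,8R,9S,10R,11R)-7,9-dihydroxy-1-oxolongipin-2-en-8-yl 3-methylbutanoate
Conditions: HF·pyridine, pyridine, THF, 0 °C → rt
Reagents that add atoms: none
Why: Buffered fluoride desilylation frees the C7 hydroxyl without acyl migration or ester hydrolysis and does not touch the enone (the descriptor at C8 changes by priority only, not in space).

**Step 16**
Reactants: 23 (4R,5S,7S,8R,9S,10R,11R)-7,9-dihydroxy-1-oxolongipin-2-en-8-yl 3-methylbutanoate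
Product: 24 (4R,5S,7S,8S,9S,10R,11R)-9-hydroxy-8-(3-methylbutanoyloxy)-1-oxolongipin-2-en-7-yl (Z)-2-methylbut-2-enoate (CNP0128158.1)
Conditions: angelic acid, 2,4,6-trichlorobenzoyl chloride, Et3N, toluene, rt; then 23, 80 °C
Reagents that add atoms: angelic acid (C/C=C(/C)C(=O)O)
Why: Yamaguchi-type acylation with the mixed anhydride of angelic acid, run without DMAP, transfers the angeloyl group without Z to E isomerisation and should select the C7 hydroxyl, because the C9 hydroxyl is flanked by the quaternary cyclobutane carbon C10 and its methyl group and is the most congested carbinol site of the ring.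

**Compound list**

1 | (R)-4-benzyloxazolidin-2-one | O=C1N[C@H](Cc2ccccc2)CO1 | starting material
2 | (benzyloxy)acetyl chloride | O=C(Cl)COCc1ccccc1 | starting material
3 | (R)-4-benzyl-3-[2-(benzyloxy)acetyl]oxazolidin-2-one | O=C1OC[C@@H](Cc2ccccc2)N1C(=O)COCc1ccccc1 | intermediate
4 | 2,2-dimethylbut-3-enal | C=CC(C)(C)C=O | starting material
5 | Z-dibutylboron enolate of 3 (not isolated) | CCCCB(CCCC)O/C(=C\OCc1ccccc1)N1C(=O)OC[C@H]1Cc1ccccc1 | intermediate
6 | (R)-4-benzyl-3-[(2R,3S)-2-(benzyloxy)-3-hydroxy-4,4-dimethylhex-5-enoyl]oxazolidin-2-one | O=C1OC[C@@H](Cc2ccccc2)N1C(=O)[C@H](OCc1ccccc1)[C@@H](O)C(C)(C)C=C | intermediate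
7 | (2R,3S)-2-(benzyloxy)-3-hydroxy-N-methoxy-N,4,4-trimethylhex-5-enamide | CON(C)C(=O)[C@H](OCc1ccccc1)[C@@H](O)C(C)(C)C=C | intermediate
8 | (2R,3S)-2-(benzyloxy)-3-[(tert-butyldimethylsilyl)oxy]-N-methoxy-N,4,4-trimethylhex-5-enamide | CON(C)C(=O)[C@H](OCc1ccccc1)[C@@H](O[Si](C)(C)C(C)(C)C)C(C)(C)C=C | intermediate
9 | hex-5-en-2-one | CC(=O)CCC=C | starting material
10 | diethylphosphonoacetic acid | CCOP(=O)(CC(=O)O)OCC | starting material
11 | (2E)-3-methylhepta-2,6-dienoic acid | C=CCC/C(C)=C/C(=O)O | intermediate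
12 | (2E,6E,9S,10R)-10-(benzyloxy)-9-[(tert-butyldimethylsilyl)oxy]-11-[methoxy(methyl)amino]-3,8,8-trimethyl-11-oxoundeca-2,6-dienoic acid | CON(C)C(=O)[C@H](OCc1ccccc1)[C@@H](O[Si](C)(C)C(C)(C)C)C(C)(C)/C=C/CC/C(C)=C/C(=O)O | intermediate
13 | acid chloride of 12 (not isolated) | CON(C)C(=O)[C@H](OCc1ccccc1)[C@@H](O[Si](C)(C)C(C)(C)C)C(C)(C)/C=C/CC/C(C)=C/C(Cl)=O | intermediate
14 | vinylketene formed from 13 by loss of HCl at the C3 methyl group (not isolated) | CON(C)C(=O)[C@H](OCc1ccccc1)[C@@H](O[Si](C)(C)C(C)(C)C)C(C)(C)/C=C/CCC(=C)C=C=O | intermediate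
15 | (2R,3S)-2-(benzyloxy)-3-[(tert-butyldimethylsilyl)oxy]-N-methoxy-N,4-dimethyl-4-[(1R,5R,7R)-2-methylidene-6-oxobicyclo[3.1.1]heptan-7-yl]pentanamide (chain on C7 of the bicycle anti to the three-carbon bridge) | CON(C)C(=O)[C@H](OCc1ccccc1)[C@@H](O[Si](C)(C)C(C)(C)C)C(C)(C)[C@H]1[C@@H]2C(=C)CC[C@H]1C2=O | intermediate
16 | (2R,3S)-2-(benzyloxy)-3-[(tert-butyldimethylsilyl)oxy]-N-methoxy-N,4-dimethyl-4-[(1R,5R,7R)-2-methyl-6-oxobicyclo[3.1.1]hept-2-en-7-yl]pentanamide | CON(C)C(=O)[C@H](OCc1ccccc1)[C@@H](O[Si](C)(C)C(C)(C)C)C(C)(C)[C@H]1[C@@H]2C(C)=CC[C@H]1C2=O | intermediate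
17 | (2R,3S)-2-(benzyloxy)-3-[(tert-butyldimethylsilyl)oxy]-N-methoxy-N,4-dimethyl-4-[(1R,5R,7R)-2-methyl-6-methylidenebicyclo[3.1.1]hept-2-en-7-yl]pentanamide | CON(C)C(=O)[C@H](OCc1ccccc1)[C@@H](O[Si](C)(C)C(C)(C)C)C(C)(C)[C@H]1[C@@H]2C(C)=CC[C@H]1C2=C | intermediate
18 | (2R,3S)-2-(benzyloxy)-3-[(tert-butyldimethylsilyl)oxy]-4-methyl-4-[(1R,5R,7R)-2-methyl-6-methylidenebicyclo[3.1.1]hept-2-en-7-yl]pentanal | O=C[C@H](OCc1ccccc1)[C@@H](O[Si](C)(C)C(C)(C)C)C(C)(C)[C@H]1[C@@H]2C(C)=CC[C@H]1C2=C | intermediate
19 | (4R,5R,7S,8S,9S,10S,11R)-8-(benzyloxy)-7-[(tert-butyldimethylsilyl)oxy]longipin-2-en-9-ol (longipinane numbering of the plan; 7,8-trans; 8,9-cis; C10 methyl syn to the C1–C3 bridge) | CC(C)(C)[Si](C)(C)O[C@@H]1[C@@H](OCc2ccccc2)[C@@H](O)[C@@]2(C)[C@@H]3CC=C(C)[C@H]2[C@@H]3C1(C)C | intermediate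
20 | (4R,5R,7S,8S,9S,10S,11R)-7-[(tert-butyldimethylsilyl)oxy]longipin-2-ene-8,9-diol | CC(C)(C)[Si](C)(C)O[C@@H]1[C@@H](O)[C@@H](O)[C@@]2(C)[C@@H]3CC=C(C)[C@H]2[C@@H]3C1(C)C | intermediate
21 | (4R,5R,7S,8S,9S,10S,11R)-7-[(tert-butyldimethylsilyl)oxy]-9-hydroxylongipin-2-en-8-yl 3-methylbutanoate | CC(C)(C)[Si](C)(C)O[C@@H]1[C@@H](OC(=O)CC(C)C)[C@@H](O)[C@@]2(C)[C@@H]3CC=C(C)[C@H]2[C@@H]3C1(C)C | intermediate
22 | (4R,5S,7S,8S,9S,10R,11R)-7-[(tert-butyldimethylsilyl)oxy]-9-hydroxy-1-oxolongipin-2-en-8-yl 3-methylbutanoate | CC(C)(C)[Si](C)(C)O[C@@H]1[C@@H](OC(=O)CC(C)C)[C@@H](O)[C@@]2(C)[C@@H]3C(=O)C=C(C)[C@H]2[C@@H]3C1(C)C | intermediate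
23 | (4R,5S,7S,8R,9S,10R,11R)-7,9-dihydroxy-1-oxolongipin-2-en-8-yl 3-methylbutanoate | O[C@@H]1[C@@H](OC(=O)CC(C)C)[C@@H](O)[C@@]2(C)[C@@H]3C(=O)C=C(C)[C@H]2[C@@H]3C1(C)C | intermediate
24 | (4R,5S,7S,8S,9S,10R,11R)-9-hydroxy-8-(3-methylbutanoyloxy)-1-oxolongipin-2-en-7-yl (Z)-2-methylbut-2-enoate (CNP0128158.1) | C/C=C(/C)C(=O)O[C@@H]1[C@@H](OC(=O)CC(C)C)[C@@H](O)[C@@]2(C)[C@@H]3C(=O)C=C(C)[C@H]2[C@@H]3C1(C)C | target

**Totals and risks**

Total steps: 16. Longest linear sequence: 15 (steps 1–4 and 6–16; step 5 makes the side arm 11).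

The three steps most likely to fail, in this order:

Risk 1 is step 11, the only step with a proposed new method. What may go wrong: hydrogen-atom transfer at the trisubstituted ring alkene followed by opening of the cyclobutane, plain reduction of the methylidene before the radical is intercepted, or poor facial control at C9. Fallback: it sets out from 18 and comes back to the route at 19 without any new compound. The ring is closed by free-radical attack on the carbonyl instead of a radical-polar crossover through chromium, using the known iron-mediated hydrogen-atom-transfer cyclisation of alkene-tethered carbonyl compounds (Fe(acac)3 in stoichiometric amount, PhSiH3, EtOH/ethylene glycol, 60 °C). The tertiary C10 radical adds directly to C9=O and the alkoxy radical is reduced by iron.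

Risk 2 is step 7. What may go wrong: closure in the fused (bicyclo[3.2.0]) sense, oligomerisation of the vinylketene because the 1,2-disubstituted, neopentyl-flanked alkene is a weak partner for a ketene, and lack of facial discrimination by the remote C7/C8 unit. Fallback: it sets out from 12 and comes back to the route at 15, using the more electrophilic keteniminium variant of the [2+2]. Acid chloride 13, made as in step 7, reacts with pyrrolidine and Et3N to give the pyrrolidine amide of 12 F1 in one operation. Tf2O and 2,4,6-collidine in 1,2-dichloroethane at 80 °C then convert this amide by O-triflation and γ-deprotonation into the vinylketeniminium triflate F2 which is not isolated; the less basic N-methoxy amide should stay untouched. Intramolecular cycloaddition gives the cyclobutaniminium triflate F3 and aqueous NaHCO3 hydrolyses it to 15, which is freed from its core diastereomer by chromatography as before.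

Risk 3 is step 16. What may go wrong: loss of site selectivity between the C7 and C9 hydroxyls, or Z to E isomerisation of the angeloyl donor on prolonged heating. Fallback: it sets out from 22 and comes back to the route at 24. Chloroacetic anhydride, pyridine and DMAP cap the C9 hydroxyl to give the 9-O-chloroacetate of 22 F4 in the first operation. HF·pyridine then converts this into the 7-hydroxy 9-O-chloroacetate F5 by freeing the C7 hydroxyl. Angeloylation as in step 16, now with a single free hydroxyl, gives the 9-O-chloroacetate of 24 F6 and thiourea with NaHCO3 in EtOH at 50 °C removes the chloroacetyl group to give 24.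

**Further compounds**

F0 | step 11 | none | none
F1 | step 7 | pyrrolidine amide of 12 | CON(C)C(=O)[C@H](OCc1ccccc1)[C@@H](O[Si](C)(C)C(C)(C)C)C(C)(C)/C=C/CC/C(C)=C/C(=O)N1CCCC1
F2 | step 7 | vinylketeniminium triflate (not isolated) | CON(C)C(=O)[C@H](OCc1ccccc1)[C@@H](O[Si](C)(C)C(C)(C)C)C(C)(C)/C=C/CCC(=C)C=C=[N+]1CCCC1.[O-]S(=O)(=O)C(F)(F)F
F3 | step 7 | cyclobutaniminium triflate (N-pyrrolidinium analogue of 15) | CON(C)C(=O)[C@H](OCc1ccccc1)[C@@H](O[Si](C)(C)C(C)(C)C)C(C)(C)[C@H]1[C@@H]2C(=C)CC[C@H]1C2=[N+]1CCCC1.[O-]S(=O)(=O)C(F)(F)F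
F4 | step 16 | 9-O-chloroacetate of 22 | CC(C)(C)[Si](C)(C)O[C@@H]1[C@@H](OC(=O)CC(C)C)[C@@H](OC(=O)CCl)[C@@]2(C)[C@@H]3C(=O)C=C(C)[C@H]2[C@@H]3C1(C)C
F5 | step 16 | 7-hydroxy 9-O-chloroacetate | O[C@@H]1[C@@H](OC(=O)CC(C)C)[C@@H](OC(=O)CCl)[C@@]2(C)[C@@H]3C(=O)C=C(C)[C@H]2[C@@H]3C1(C)C
F6 | step 16 | 9-O-chloroacetate of 24 | C/C=C(/C)C(=O)O[C@@H]1[C@@H](OC(=O)CC(C)C)[C@@H](OC(=O)CCl)[C@@]2(C)[C@@H]3C(=O)C=C(C)[C@H]2[C@@H]3C1(C)C
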